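**Assumption:** the target has no stereocentre and no stereogenic double bond outside a ring, so it is achiral and only the constitution has to be made.

## Retrosynthetic overview

1. Target 12 comes from its 7-O-acetate 11 by deacetylation.
2. Key disconnection: the C3–C4 bond and the lactone C–O bond of the upper (3-aryloxy) coumarin, giving salicylaldehyde 2 and aryloxyacetic acid 8 (Perkin–Oglialoro aldol-type condensation). This pyranone ring is formed last.
3. Acid 8 comes from scopoletin 5 and tert-butyl bromoacetate, so the ether oxygen on C3 is in place before the upper ring exists.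
4. The lower coumarin 5 is formed first, from aldehyde 2 and a stabilised ylide (Wittig olefination, then lactonisation).
5. Both halves come from aldehyde 2, made from cheap 2,4,5-trimethoxybenzaldehyde 1.

## Route

**Step 1**
Reactants: 1 2,4,5-trimethoxybenzaldehyde
Product: 2 2,4-dihydroxy-5-methoxybenzaldehyde
Conditions: AlCl3 (5 equiv), CH2Cl2, 0 °C to rt, 24 h; then ice / 1 M HCl
Reagents that add atoms: none
Why: Lewis-acid ether cleavage in which AlCl3 bound to the carbonyl removes only the chelating ortho methyl and the conjugated para methyl, while the meta (5-) methoxy group is not activated and stays.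

**Step 2**
Reactants: 2 2,4-dihydroxy-5-methoxybenzaldehyde; 3 ethyl (triphenylphosphoranylidene)acetate
Product: 5 scopoletin (7-hydroxy-6-methoxy-2H-chromen-2-one), via (Z)-cinnamate ester 4 (not isolated)
Conditions: N,N-diethylaniline, reflux (about 215 °C), N2, 4 h
Reagents that add atoms: none
Why: Wittig olefination of the free salicylaldehyde gives the cinnamate, whose E isomer equilibrates at this temperature to the Z isomer 4, which lactonises onto the ortho phenol with loss of ethanol; no stereocentre is formed.

**Step 3**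
Reactants: 5 scopoletin; 6 tert-butyl bromoacetate
Product: 7 tert-butyl 2-[(6-methoxy-2-oxo-2H-chromen-7-yl)oxy]acetate
Conditions: K2CO3 (2 equiv), acetone, reflux, 6 h
Reagents that add atoms: none
Why: Williamson ether synthesis (SN2) of the only phenol on a very reactive alpha-bromo ester; the lactone is untouched by anhydrous carbonate.

**Step 4**
Reactants: 7 tert-butyl 2-[(6-methoxy-2-oxo-2H-chromen-7-yl)oxy]acetate
Product: 8 2-[(6-methoxy-2-oxo-2H-chromen-7-yl)oxy]acetic acid
Conditions: CF3CO2H / CH2Cl2 (1:2), rt, 3 h; evaporate, triturate with Et2O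
Reagents that add atoms: none
Why: Acid-mediated tert-butyl ester cleavage (E1 loss of isobutene) frees the acid without the hydroxide that would open the lactone.

**Step 5**
Reactants: 2 2,4-dihydroxy-5-methoxybenzaldehyde (1.0 equiv); 8 2-[(6-methoxy-2-oxo-2H-chromen-7-yl)oxy]acetic acid (1.2 equiv)
Product: 11 6-methoxy-3-[(6-methoxy-2-oxo-2H-chromen-7-yl)oxy]-2-oxo-2H-chromen-7-yl acetate, via diacetoxy aldehyde 9 (not isolated), via mixed anhydride 10 (not isolated)
Conditions: Ac2O (10 equiv), Et3N (4 equiv), 115 °C, N2, 8 h; pour into ice water, filter, recrystallise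
Reagents that add atoms: acetic anhydride, CC(=O)OC(C)=O
Why: Perkin–Oglialoro condensation, in which Et3N enolises the mixed anhydride 10 (its alpha-aryloxy CH2 is more acidic than that of Ac2O) and the enolate adds intermolecularly to the aldehyde of 9 in an aldol addition that forms C3–C4, after which acyl transfer, loss of acetic acid and lactonisation close the coumarin; no stereocentre is formed.

**Step 6**
Reactants: 11 6-methoxy-3-[(6-methoxy-2-oxo-2H-chromen-7-yl)oxy]-2-oxo-2H-chromen-7-yl acetate
Product: 12 7-hydroxy-6-methoxy-3-[(6-methoxy-2-oxo-2H-chromen-7-yl)oxy]-2H-chromen-2-one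
Conditions: HCl (1.25 M in MeOH), THF, 45 °C, 4 h
Reagents that add atoms: none
Why: Acid-catalysed transesterification removes the labile phenyl acetate as methyl acetate, while both coumarin lactones (which stay ring-closed under acid), the ether link and the methyl ethers are inert.

## Compound list

1 | 2,4,5-trimethoxybenzaldehyde | COc1cc(OC)c(OC)cc1C=O | starting material
2 | 2,4-dihydroxy-5-methoxybenzaldehyde | COc1cc(C=O)c(O)cc1O | intermediate
3 | ethyl (triphenylphosphoranylidene)acetate | CCOC(=O)C=P(c1ccccc1)(c1ccccc1)c1ccccc1 | starting material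
4 | ethyl (Z)-3-(2,4-dihydroxy-5-methoxyphenyl)acrylate (not isolated) | CCOC(=O)/C=C\c1cc(OC)c(O)cc1O | intermediate
5 | scopoletin, 7-hydroxy-6-methoxy-2H-chromen-2-one | COc1cc2ccc(=O)oc2cc1O | intermediate
6 | tert-butyl bromoacetate | CC(C)(C)OC(=O)CBr | starting material
7 | tert-butyl 2-[(6-methoxy-2-oxo-2H-chromen-7-yl)oxy]acetate | COc1cc2ccc(=O)oc2cc1OCC(=O)OC(C)(C)C | intermediate
8 | 2-[(6-methoxy-2-oxo-2H-chromen-7-yl)oxy]acetic acid | COc1cc2ccc(=O)oc2cc1OCC(=O)O | intermediate
9 | 2,4-diacetoxy-5-methoxybenzaldehyde (not isolated) | COc1cc(C=O)c(OC(C)=O)cc1OC(C)=O | intermediate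
10 | acetic 2-[(6-methoxy-2-oxo-2H-chromen-7-yl)oxy]acetic anhydride (not isolated) | COc1cc2ccc(=O)oc2cc1OCC(=O)OC(C)=O | intermediate
11 | 6-methoxy-3-[(6-methoxy-2-oxo-2H-chromen-7-yl)oxy]-2-oxo-2H-chromen-7-yl acetate | COc1cc2cc(Oc3cc4oc(=O)ccc4cc3OC)c(=O)oc2cc1OC(C)=O | intermediate
12 | 7-hydroxy-6-methoxy-3-[(6-methoxy-2-oxo-2H-chromen-7-yl)oxy]-2H-chromen-2-one | COc1cc2cc(Oc3cc4oc(=O)ccc4cc3OC)c(=O)oc2cc1O | target

## Summary

Total step count: 6. Longest linear sequence: 6 steps (1 → 2 → 5 → 7 → 8 → 11 → 12); aldehyde 2 is used a second time in step 5.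

## Steps most likely to fail, with fallbacks

**Step 1 (regioselective double demethylation).** The risk is over- or under-demethylation. This fallback does not set out from a numbered compound: it replaces 1 by a second cheap commercial aldehyde and comes back to the route at 2. Isovanillin F1 is benzylated (benzyl bromide, K2CO3, DMF) to 3-benzyloxy-4-methoxybenzaldehyde F2. Baeyer–Villiger (Dakin-type) oxidation with mCPBA in CH2Cl2 gives 3-benzyloxy-4-methoxyphenyl formate F3, and K2CO3 in MeOH releases 3-benzyloxy-4-methoxyphenol F4. Ortho-formylation (MgCl2, Et3N, paraformaldehyde, MeCN, reflux) at the unhindered position para to the benzyloxy group gives 4-benzyloxy-2-hydroxy-5-methoxybenzaldehyde F5. Hydrogenolysis (H2, 10% Pd/C, EtOAc, rt) then gives 2. Here every oxygen substituent is placed by construction, with no selective ether cleavage.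

**Step 2 (high-temperature Wittig and lactonisation on a free diphenol).** The risk is a moderate yield and tar. The fallback sets out from 2 and comes back at 5. Knoevenagel condensation of 2 with Meldrum's acid (piperidinium acetate cat., EtOH, rt then reflux) gives 7-hydroxy-6-methoxy-2-oxo-2H-chromene-3-carboxylic acid F6, with lactonisation and loss of acetone. Protodecarboxylation (Cu powder, quinoline, 200 °C) then gives scopoletin 5.

**Step 5 (Perkin–Oglialoro condensation).** The risks are competing enolisation of Ac2O, which would give scopoletin acetate, and incomplete conversion. The fallback sets out from 2 and 8 and comes back at 12. Selective protection of the non-chelated 4-OH of 2 (chloromethyl methyl ether, K2CO3, acetone, rt) gives 2-hydroxy-5-methoxy-4-(methoxymethoxy)benzaldehyde F7. Steglich esterification with 8 (DCC, cat. DMAP, CH2Cl2) gives 2-formyl-4-methoxy-5-(methoxymethoxy)phenyl 2-[(6-methoxy-2-oxo-2H-chromen-7-yl)oxy]acetate F8. DBU in MeCN at 60 °C closes this by intramolecular aldol condensation to 6-methoxy-7-(methoxymethoxy)-3-[(6-methoxy-2-oxo-2H-chromen-7-yl)oxy]-2H-chromen-2-one F9. HCl in MeOH/THF removes the methoxymethyl group and gives 12 directly.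

## Further compounds

F1 | step 1 | isovanillin, 3-hydroxy-4-methoxybenzaldehyde (bought) | COc1ccc(C=O)cc1O
F2 | step 1 | 3-benzyloxy-4-methoxybenzaldehyde | COc1ccc(C=O)cc1OCc1ccccc1
F3 | step 1 | 3-benzyloxy-4-methoxyphenyl formate | COc1ccc(OC=O)cc1OCc1ccccc1
F4 | step 1 | 3-benzyloxy-4-methoxyphenol | COc1ccc(O)cc1OCc1ccccc1
F5 | step 1 | 4-benzyloxy-2-hydroxy-5-methoxybenzaldehyde | COc1cc(C=O)c(O)cc1OCc1ccccc1
F6 | step 2 | 7-hydroxy-6-methoxy-2-oxo-2H-chromene-3-carboxylic acid | COc1cc2cc(C(=O)O)c(=O)oc2cc1O
F7 | step 5 | 2-hydroxy-5-methoxy-4-(methoxymethoxy)benzaldehyde | COCOc1cc(O)c(C=O)cc1OC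
F8 | step 5 | 2-formyl-4-methoxy-5-(methoxymethoxy)phenyl 2-[(6-methoxy-2-oxo-2H-chromen-7-yl)oxy]acetate | COCOc1cc(OC(=O)COc2cc3oc(=O)ccc3cc2OC)c(C=O)cc1OC
F9 | step 5 | 6-methoxy-7-(methoxymethoxy)-3-[(6-methoxy-2-oxo-2H-chromen-7-yl)oxy]-2H-chromen-2-one | COCOc1cc2oc(=O)c(Oc3cc4oc(=O)ccc4cc3OC)cc2cc1OC
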